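At early times the gamma run reads 1% at 3.00 min, and its left-handed product climbs faster between 8.00 min and 12.0 min than it did before 8.00 min. From 8.00 min to 12.0 min the reading grows by a factor of 2.25, and the square of the time ratio is 2.25. This looks like an induction period followed by a square law, as if catalyst were growing steadily out of precatalyst.

| flask | left-handed substrate | right-handed substrate | reagent | precatalyst | added ligand | temperature | remark | time |
|---|---|---|---|---|---|---|---|---|
| eta | 1 M | 1 M | 2 M | 100 mM | 770 mM | 55 °C | run made earlier |  |
| gamma | 1 M | 1 M | 2 M | 220 mM | 770 mM | 75 °C | run made earlier |  |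
| alder | 1.0 M | 1.0 M | 2.00 M | 150 mM | 770 mM |  | at 60 °C until 8.0 min, from then on at 90 °C | 12 min |
| elm | 1.0 M | 1.0 M | 2.00 M | 150 mM | 770 mM | 90 °C |  | 12 min |
| larch | 1.0 M | 1.0 M | 2.00 M | 150 mM | 770 mM | 60 °C |  | 12 min |

- eta (time / min: left-handed product / %): 4.00: 0; 12.0: 2; 15.0: 3; 30.0: 2; 50.0: 0; 60.0: 2
- gamma (time / min: left-handed product / %): 2.00: 0; 3.00: 1; 4.00: 1; 8.00: 4; 12.0: 9; 20.0: 18

(readings scatter by 1.5 percentage points)

- the flask that comes out highest in amount of left-handed product, in percent of the left-handed substrate and right-handed substrate together charged, or "all alike" when all lie within 1.5 percentage points (alder / elm / larch / all alike)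
- left-handed product at the end, in percent of the left-handed substrate and right-handed substrate together charged, alder
- left-handed product at the end, in percent of the left-handed substrate and right-handed substrate together charged, elm
- left-handed product at the end, in percent of the left-handed substrate and right-handed substrate together charged, larch

Dividing a reading by its precatalyst and by the square of its time makes time drop out. Gamma's number at 12.0 min over eta's at 60.0 min is 51.1: this is the warming gain from 55 °C to 75 °C. It is rough, since eta's 2% stands close to the scatter of 1.5 percentage points.

For whoever takes over the bench, this is the reckoning made here, spreading the gain evenly over the degrees. Larch lies a quarter of the way up that span and should show about 0.321%. Elm's square law runs to 117%, above the 50.0% that the left-handed substrate allows, so elm must bend away from the law and should end somewhere under that ceiling. Alder's hot stretch gives 13.0%, and its cold stretch adds 0.143%, far less. Nearly all of alder's reckoned product therefore belongs to the hot stretch, which counts by the square of the time left after the change, so that time is not to be touched if alder's figure is to hold.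

The forecast also names elm highest, but gives elm 25% (13% to 38%), lower than the square law's figure here, with the remark “Substrate depletion applies”. For alder it gives 9% (4% to 15%) and for larch 1% (0% to 3%).

Elm comes out highest at 37.0%, with alder at 12.8% and larch at 0.291%.

    reagent + catalyst + right-handed substrate → catalyst + right-handed product (k = 0.970 M⁻² min⁻¹, Ea = 67.0 kJ mol⁻¹)
    2 catalyst ⇌ resting dimer, settled at all times (K = 1.50 M⁻¹, ΔH = −39.0 kJ mol⁻¹)
    reagent + catalyst + left-handed substrate → catalyst + left-handed product (k = 4.20 M⁻² min⁻¹, Ea = 71.0 kJ mol⁻¹)
    catalyst + added ligand ⇌ idle complex, settled at all times (K = 2.10 M⁻¹, ΔH = −48.0 kJ mol⁻¹)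
    precatalyst → catalyst (k = 0.0760 min⁻¹, Ea = 97.0 kJ mol⁻¹)
    (constants at 90 °C)

At 12.0 min elm still holds 13.0% left-handed substrate and has made 13.4% right-handed product. Carried to larch left for 120 min, the warming gain and the square law give 32.1%, and that flask stands at 18.2%.

(The earlier runs and the new flask are calculated with constants of no real substance.)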